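## Structural features

The target is a B-type proanthocyanidin trimer of three 2-aryl-chroman-3-ol (flavan-3-ol) units: an upper (+)-catechin, a middle (+)-gallocatechin and a lower (+)-catechin. Each unit has a 5,7-dioxygenated A ring, a pyran C ring and a catechol or pyrogallol B ring. Two C(sp3)–C(sp2) interflavan bonds join them: C4 of the upper C ring to C8 of the middle A ring, and C4 of the middle C ring to C8 of the lower A ring. The eight stereocentres form three contiguous groups: upper C2/C3/C4 (2R, 2,3-trans, 3,4-trans, a 4α bond), middle C2/C3/C4 (2R, 2,3-trans but 3,4-cis, a 4β bond on the face of the 3-OH) and lower C2/C3 (2R,3S). Thirteen phenols (one pyrogallol), interflavan bonds that ionise in acid and C2 centres that epimerise in base make the free compound fragile, so every phenol should stay masked until a last, neutral step. The real difficulty is C4 of the middle unit. It is a diarylmethine with four ortho substituents whose aryl group must lie cis to O3, whereas flavan-4-yl cations of the 2,3-trans series are expected to take up a free arene trans to O3. The bond must also go to C8 and not C6 of the lower A ring. The key step exploits two features: O3 and C4 of the middle C ring are vicinal, and C8 of the lower A ring has both ortho positions occupied by oxygen. A single silicon atom bridging O3 and that C8 can therefore hand the ring to C4 only by ipso attack and only on the O3 face.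

## Logic of the disconnections

16 to 15: the fourteen O–CH2Ph bonds are cut. Benzyl ethers are the one mask that comes off under neutral hydrogenolysis, which the acid-labile interflavan bonds and base-labile C2 centres tolerate. The forward step must remove all fourteen without touching the two benzylic C4–aryl bonds.

15 to 14 + 13: the upper C4–middle C8 bond is cut as a Friedel–Crafts alkylation. This bond has the natural 3,4-trans geometry that a free arene is expected to give with a 2,3-trans cation, so it is left to well-precedented chemistry and placed after the hard bond. The forward step demands attack by C8 of the gallocatechin unit of 13 (not a C6 position) from the α face of the cation derived from 14.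

13 to 11 (through 12): the middle C4–lower C8 bond is cut, and the lower C8 is reconnected to a silicon atom on O3 of the middle unit. In one sentence: the lower catechin is handed from silicon on O3 to C4 by an intramolecular ipso-Friedel–Crafts substitution, a 1,4-aryl shift from Si to C. This replaces a stereochemical preference by connectivity. The hardest bond and its stereocentre fall back to two monomers joined by an Si–O bond that needs no selectivity. The forward step demands that intramolecular ipso capture of the C4 cation outruns intermolecular alkylation and protodesilylation.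

11 to 8 + 4 (through 10 and 9): the Si–O3 and Si–C8 bonds are cut. This gives a gallocatechin-type unit with a free 3-OH and a C4 leaving group, and a lower unit marked at C8 by bromine. The forward step demands monoarylation of a dichlorosilane and silylation of a hindered secondary alcohol.

8 to 7 to 6 to 5: the C4–OMe bond is traced back to the C4 carbonyl of dihydromyricetin, which supplies C2 and C3 of the middle unit in the correct 2,3-trans configuration. Reduction and benzylic solvolysis differentiate O4 (leaving group) from O3 (tether site) without protecting-group steps on O3. The forward steps demand that C2 survives the basic benzylation.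

4 to 3 to 2 to 1, and 14 to 2: the C8–Br bond, the benzyl ethers and the C4–O bond of the upper electrophile are cut back to (+)-catechin, which supplies C2 and C3 of both the upper and lower units. Bromination must choose C8 over C6, and the C4 oxidation of 2 must stop at the ether.

## Other disconnections considered

Alternative 1: the first that comes to mind. The middle C4–lower C8 bond is cut as an intermolecular Lewis-acid Friedel–Crafts alkylation of free nucleophile 3 by the cation from 8, giving dimer A1. With an untethered arene the cation of a 2,3-trans flavan-3-ol is expected to be attacked on the α face, anti to O3, which is the same preference used to advantage in step 10. The 3,4-trans dimer A1, epimeric with 13 at the middle C4, would therefore be expected as the main product, and nothing in the substrate could reverse this. C8 versus C6 selectivity would also rest only on relative nucleophilicity. The chosen plan uses the same cation but removes both choices through the tether.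

Alternative 2: O1–C2 and C3–C4 of the middle C ring are cut as a hetero-Diels–Alder reaction. The o-quinone methide generated from benzhydrol A2 would add to (E)-styrylboronate A3, and the C–B bond would then be oxidised. This would build the middle unit in place, and the (E)-alkene would translate into 2,3-trans. However, the endo preference of aryl dienophiles would be expected to place the C2 aryl cis to the C4 aryl, which after oxidation is again the 3,4-trans series. No nearby stereocentre controls the absolute sense of addition. It would also rebuild from scratch a C6–C3–C6 unit that 5 supplies with C2 and C3 already set, at a cost of several steps.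

Alternative 3: the middle C4–lower C8 bond is cut at the ketone oxidation level. Aryllithium 9 would add to the C4 carbonyl of 6 after 3-O-benzylation, giving tertiary carbinol A4, and ionic hydrogenation would write the C4–H bond last. The C–C bond would need no stereocontrol, which is attractive. The configuration of C4 would then depend on the face from which an external hydride meets a planar, hindered 4-aryl cation. In the 2,3-trans series the equatorial 3-substituent differentiates the faces only weakly, and a small nucleophile may prefer the axial β face, which would again leave the aryl group trans. The chosen plan fixes the face by a one-atom tether; a variant of this alternative in which the hydride comes from C3 by a 1,2-shift is kept as the fallback for the key step.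

Key step: step 8

Assumption: 8 and 14 are written as their expected main 4β epimers; any 4α epimer ionises to the same cation and need not be separated.

## Steps

Step 1
Reactants: 1 (+)-catechin
Product: 2 5,7,3',4'-tetra-O-benzyl-(+)-catechin
Conditions: BnBr (4.4 equiv), K2CO3, DMF, 0 °C to rt
Reagents that add atoms: benzyl bromide, BrCc1ccccc1
Why: Williamson etherification; carbonate deprotonates only the four phenols, so the C3 alcohol stays free and C2/C3 are untouched.

Step 2
Reactants: 2 5,7,3',4'-tetra-O-benzyl-(+)-catechin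
Product: 3 3,5,7,3',4'-penta-O-benzyl-(+)-catechin
Conditions: NaH, BnBr, DMF, 0 °C to rt
Reagents that add atoms: benzyl bromide, BrCc1ccccc1
Why: Williamson etherification of the secondary alkoxide; the unit is lithiated later, so no acidic OH may remain; no stereocentre is affected.

Step 3
Reactants: 3 3,5,7,3',4'-penta-O-benzyl-(+)-catechin
Product: 4 8-bromo-3,5,7,3',4'-penta-O-benzyl-(+)-catechin
Conditions: NBS (1.0 equiv), CH2Cl2, −78 °C to rt
Reagents that add atoms: N-bromosuccinimide, O=C1CCC(=O)N1Br
Why: Electrophilic aromatic bromination; of the two free A-ring positions, C8 (between O1 and 7-OBn) is expected to react first, as is usual for benzylated flavan-3-ols, which marks the future interflavan carbon.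

Step 4
Reactants: 5 (+)-dihydromyricetin
Product: 6 5,7,3',4',5'-penta-O-benzyl-(+)-dihydromyricetin
Conditions: BnBr (5.5 equiv), K2CO3, DMF, rt, N2, dark
Reagents that add atoms: benzyl bromide, BrCc1ccccc1
Why: Williamson etherification of the five phenols (the chelated 5-OH last); the α-ketol OH is not alkylated by carbonate. C2 and C3 should be retained if ring opening to the chalcone is avoided by mild base and exclusion of air.

Step 5
Reactants: 6 5,7,3',4',5'-penta-O-benzyl-(+)-dihydromyricetin
Product: 7 (2R,3S,4R)-5,7-bis(benzyloxy)-2-[3,4,5-tris(benzyloxy)phenyl]chromane-3,4-diol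
Conditions: NaBH4, THF/EtOH, 0 °C
Reagents that add atoms: none
Why: Carbonyl reduction; axial hydride attack on the β face of the half-chair chromanone should give the equatorial 4α-alcohol, trans to the 3β-OH. This C4 configuration is not carried into the target.

Step 6
Reactants: 7 (2R,3S,4R)-5,7-bis(benzyloxy)-2-[3,4,5-tris(benzyloxy)phenyl]chromane-3,4-diol
Product: 8 (2R,3S,4S)-5,7-bis(benzyloxy)-4-methoxy-2-[3,4,5-tris(benzyloxy)phenyl]chroman-3-ol
Conditions: MeOH/CH2Cl2, PPTS (cat.), rt
Reagents that add atoms: methanol, CO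
Why: SN1 solvolysis; only the benzylic 4-OH ionises (A-ring-stabilised cation) and the large excess of methanol captures it, mainly on the axial β face. This differentiates O4 (leaving group) from O3 (free, tether site) without a protecting group.

Step 7
Reactants: 4 8-bromo-3,5,7,3',4'-penta-O-benzyl-(+)-catechin; 8 (2R,3S,4S)-5,7-bis(benzyloxy)-4-methoxy-2-[3,4,5-tris(benzyloxy)phenyl]chroman-3-ol
Product: 11 (2R,3S,4S)-5,7-bis(benzyloxy)-4-methoxy-2-[3,4,5-tris(benzyloxy)phenyl]chroman-3-yl dimethyl[(2R,3S)-3,5,7-tris(benzyloxy)-2-(3,4-bis(benzyloxy)phenyl)chroman-8-yl]silyl ether, via 8-lithio-penta-O-benzyl-(+)-catechin 9 (not isolated), via 8-(chlorodimethylsilyl)-penta-O-benzyl-(+)-catechin 10 (not isolated)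
Conditions: 4, t-BuLi (2.0 equiv), THF, −78 °C; transfer into Me2SiCl2 (5 equiv), THF, −78 °C to rt; evaporate volatiles; 8, imidazole, CH2Cl2, 0 °C to rt; chromatography on Et3N-deactivated silica
Reagents that add atoms: dichlorodimethylsilane, C[Si](C)(Cl)Cl
Why: Bromine–lithium exchange, substitution at silicon and silylation of the C3 alcohol, i.e. a temporary silicon tether. Inverse addition to excess dichlorosilane should suppress diarylation; no stereocentre changes.

Step 8
Reactants: 11 (2R,3S,4S)-5,7-bis(benzyloxy)-4-methoxy-2-[3,4,5-tris(benzyloxy)phenyl]chroman-3-yl dimethyl[(2R,3S)-3,5,7-tris(benzyloxy)-2-(3,4-bis(benzyloxy)phenyl)chroman-8-yl]silyl ether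
Product: 13 5,7,3',4',5'-penta-O-benzyl-(+)-gallocatechin-(4β→8)-3,5,7,3',4'-penta-O-benzyl-(+)-catechin, via 3-O-[dimethyl(triflyloxy)silyl] dimer 12 (not isolated)
Conditions: TMSOTf (1.2 equiv), 2,6-di-tert-butyl-4-methylpyridine, CH2Cl2 (0.002 M), −78 to −30 °C; then K2CO3, MeOH/THF/H2O, rt
Reagents that add atoms: none
Why: Proposed new method: TMSOTf ionises the C4–OMe bond of 11 to the A-ring-stabilised flavan-4-yl cation; the silicon-bound C8 of the lower catechin, four atoms away (C4–C3–O–Si–C8), attacks it at the ipso carbon, the arenium ion is stabilised by its 5-, 7- and 1-oxygens and by β-silicon, and loss of silicon to triflate (giving 12) rearomatises the ring. The closest known reaction types are the desilylative ipso-Friedel–Crafts substitution of arylsilanes and the silicon-tethered intramolecular delivery of aryl groups to glycosyl oxocarbenium ions, which gives 1,2-cis C-aryl glycosides. No ring of the product is closed; the transient spiro 1-oxa-2-silacyclopentane forms by a 5-exo-trig attack on the cation and is opened again in the same step. The one new stereocentre, C4 of the middle unit, is controlled by C3: the one-atom tether on the β-oxygen can reach only the β face, which is also the axial face of the half-chair cation, so the aryl group should end cis to O3 (4β) whatever the configuration of the methoxy group was. Selectivity for C8 over C6 follows from the ipso geometry, since both ortho neighbours of the silylated carbon carry oxygen and C6 would need a strained seven-membered meta-bridged transition state. The step needs intramolecular capture to outrun intermolecular alkylation and protodesilylation, which high dilution and the hindered pyridine base are meant to secure. Carbonate methanolysis then cleaves the O–Si bond and frees the 3-OH.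

Step 9
Reactants: 2 5,7,3',4'-tetra-O-benzyl-(+)-catechin
Product: 14 (2R,3S,4S)-5,7-bis(benzyloxy)-2-[3,4-bis(benzyloxy)phenyl]-4-(2-ethoxyethoxy)chroman-3-ol
Conditions: DDQ (2 equiv), 2-ethoxyethanol, CH2Cl2, rt
Reagents that add atoms: 2-ethoxyethanol, CCOCCO
Why: DDQ benzylic oxidation; hydride abstraction at C4 gives the A-ring-stabilised cation, which the alcohol captures. This is an established way to activate C4 of benzylated flavan-3-ols; the new C4 centre is lost again in step 10.

Step 10
Reactants: 14 (2R,3S,4S)-5,7-bis(benzyloxy)-2-[3,4-bis(benzyloxy)phenyl]-4-(2-ethoxyethoxy)chroman-3-ol; 13 5,7,3',4',5'-penta-O-benzyl-(+)-gallocatechin-(4β→8)-3,5,7,3',4'-penta-O-benzyl-(+)-catechin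
Product: 15 5,7,3',4'-tetra-O-benzyl-(+)-catechin-(4α→8)-5,7,3',4',5'-penta-O-benzyl-(+)-gallocatechin-(4β→8)-3,5,7,3',4'-penta-O-benzyl-(+)-catechin
Conditions: TMSOTf (cat.), CH2Cl2, −78 °C, 13 in slight excess
Reagents that add atoms: none
Why: Lewis-acid Friedel–Crafts interflavan coupling; the cation from 14 should be attacked by C8 of the gallocatechin unit of 13, the most nucleophilic free position (the C6 carbons lie between two benzyloxy groups). The bulky arene is expected to enter on the α face, anti to the C3 oxygen of the electrophile, setting the 3,4-trans (4α) bond of the upper unit.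

Step 11
Reactants: 15 5,7,3',4'-tetra-O-benzyl-(+)-catechin-(4α→8)-5,7,3',4',5'-penta-O-benzyl-(+)-gallocatechin-(4β→8)-3,5,7,3',4'-penta-O-benzyl-(+)-catechin
Product: 16 (+)-catechin-(4α→8)-(+)-gallocatechin-(4β→8)-(+)-catechin (CNP0302529.2)
Conditions: H2 (1 atm), Pd(OH)2/C, THF/MeOH/H2O, rt; filtration under Ar, lyophilisation
Reagents that add atoms: none
Why: Hydrogenolysis of the fourteen benzyl ethers; the neutral medium should spare the acid-labile interflavan bonds and the base-labile C2 centres, and the doubly benzylic C4–aryl bonds are not expected to cleave.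

## Compound list

1 | (+)-catechin, (2R,3S) | Oc1cc(O)c2c(c1)O[C@H](c1ccc(O)c(O)c1)[C@@H](O)C2 | starting material

2 | 5,7,3',4'-tetra-O-benzyl-(+)-catechin | O(Cc3ccccc3)c1cc(OCc3ccccc3)c2c(c1)O[C@H](c1ccc(OCc3ccccc3)c(OCc3ccccc3)c1)[C@@H](O)C2 | intermediate

3 | 3,5,7,3',4'-penta-O-benzyl-(+)-catechin | O(Cc3ccccc3)c1cc(OCc3ccccc3)c2c(c1)O[C@H](c1ccc(OCc3ccccc3)c(OCc3ccccc3)c1)[C@@H](OCc3ccccc3)C2 | intermediate

4 | 8-bromo-3,5,7,3',4'-penta-O-benzyl-(+)-catechin | O(Cc3ccccc3)c1cc(OCc3ccccc3)c2c(c1Br)O[C@H](c1ccc(OCc3ccccc3)c(OCc3ccccc3)c1)[C@@H](OCc3ccccc3)C2 | intermediate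

5 | (+)-dihydromyricetin (ampelopsin), (2R,3R) | Oc1cc(O)c2c(c1)O[C@H](c1cc(O)c(O)c(O)c1)[C@@H](O)C2=O | starting material

6 | 5,7,3',4',5'-penta-O-benzyl-(+)-dihydromyricetin | O(Cc3ccccc3)c1cc(OCc3ccccc3)c2c(c1)O[C@H](c1cc(OCc3ccccc3)c(OCc3ccccc3)c(OCc3ccccc3)c1)[C@@H](O)C2=O | intermediate

7 | (2R,3S,4R)-5,7-bis(benzyloxy)-2-[3,4,5-tris(benzyloxy)phenyl]chromane-3,4-diol (2,3-trans-3,4-trans) | O(Cc3ccccc3)c1cc(OCc3ccccc3)c2c(c1)O[C@H](c1cc(OCc3ccccc3)c(OCc3ccccc3)c(OCc3ccccc3)c1)[C@@H](O)[C@@H]2O | intermediate

8 | (2R,3S,4S)-5,7-bis(benzyloxy)-4-methoxy-2-[3,4,5-tris(benzyloxy)phenyl]chroman-3-ol (4β-OMe, main epimer) | O(Cc3ccccc3)c1cc(OCc3ccccc3)c2c(c1)O[C@H](c1cc(OCc3ccccc3)c(OCc3ccccc3)c(OCc3ccccc3)c1)[C@@H](O)[C@H]2OC | intermediate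

9 | 8-lithio-3,5,7,3',4'-penta-O-benzyl-(+)-catechin | O(Cc3ccccc3)c1cc(OCc3ccccc3)c2c(c1[Li])O[C@H](c1ccc(OCc3ccccc3)c(OCc3ccccc3)c1)[C@@H](OCc3ccccc3)C2 | intermediate (not isolated)

10 | 8-(chlorodimethylsilyl)-3,5,7,3',4'-penta-O-benzyl-(+)-catechin | O(Cc3ccccc3)c1cc(OCc3ccccc3)c2c(c1[Si](C)(C)Cl)O[C@H](c1ccc(OCc3ccccc3)c(OCc3ccccc3)c1)[C@@H](OCc3ccccc3)C2 | intermediate (not isolated)

11 | 3-O-[dimethyl(penta-O-benzyl-(+)-catechin-8-yl)silyl] ether of 8 | O(Cc3ccccc3)c1cc(OCc3ccccc3)c2c(c1)O[C@H](c1cc(OCc3ccccc3)c(OCc3ccccc3)c(OCc3ccccc3)c1)[C@@H](O[Si](C)(C)c1c(OCc3ccccc3)cc(OCc3ccccc3)c4c1O[C@H](c1ccc(OCc3ccccc3)c(OCc3ccccc3)c1)[C@@H](OCc3ccccc3)C4)[C@H]2OC | intermediate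

12 | 3-O-[dimethyl(triflyloxy)silyl] derivative of dimer 13 | O(Cc3ccccc3)c1cc(OCc3ccccc3)c2c(c1)O[C@H](c1cc(OCc3ccccc3)c(OCc3ccccc3)c(OCc3ccccc3)c1)[C@@H](O[Si](C)(C)OS(=O)(=O)C(F)(F)F)[C@H]2c1c(OCc3ccccc3)cc(OCc3ccccc3)c2c1O[C@H](c1ccc(OCc3ccccc3)c(OCc3ccccc3)c1)[C@@H](OCc3ccccc3)C2 | intermediate (not isolated)

13 | 5,7,3',4',5'-penta-O-benzyl-(+)-gallocatechin-(4β→8)-3,5,7,3',4'-penta-O-benzyl-(+)-catechin (upper unit 2,3-trans-3,4-cis, free 3-OH) | O(Cc3ccccc3)c1cc(OCc3ccccc3)c2c(c1)O[C@H](c1cc(OCc3ccccc3)c(OCc3ccccc3)c(OCc3ccccc3)c1)[C@@H](O)[C@H]2c1c(OCc3ccccc3)cc(OCc3ccccc3)c2c1O[C@H](c1ccc(OCc3ccccc3)c(OCc3ccccc3)c1)[C@@H](OCc3ccccc3)C2 | intermediate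

14 | (2R,3S,4S)-5,7-bis(benzyloxy)-2-[3,4-bis(benzyloxy)phenyl]-4-(2-ethoxyethoxy)chroman-3-ol (main epimer) | O(Cc3ccccc3)c1cc(OCc3ccccc3)c2c(c1)O[C@H](c1ccc(OCc3ccccc3)c(OCc3ccccc3)c1)[C@@H](O)[C@H]2OCCOCC | intermediate

15 | tetradeca-O-benzyl trimer: tetra-O-benzyl-(+)-catechin-(4α→8)-penta-O-benzyl-(+)-gallocatechin-(4β→8)-penta-O-benzyl-(+)-catechin | O(Cc3ccccc3)c1cc(OCc3ccccc3)c2c(c1)O[C@H](c1ccc(OCc3ccccc3)c(OCc3ccccc3)c1)[C@@H](O)[C@@H]2c1c(OCc3ccccc3)cc(OCc3ccccc3)c2c1O[C@H](c1cc(OCc3ccccc3)c(OCc3ccccc3)c(OCc3ccccc3)c1)[C@@H](O)[C@H]2c1c(OCc3ccccc3)cc(OCc3ccccc3)c2c1O[C@H](c1ccc(OCc3ccccc3)c(OCc3ccccc3)c1)[C@@H](OCc3ccccc3)C2 | intermediate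

16 | (+)-catechin-(4α→8)-(+)-gallocatechin-(4β→8)-(+)-catechin (CNP0302529.2) | Oc1cc(O)c2c(c1)O[C@H](c1ccc(O)c(O)c1)[C@@H](O)[C@@H]2c1c(O)cc(O)c2c1O[C@H](c1cc(O)c(O)c(O)c1)[C@@H](O)[C@H]2c1c(O)cc(O)c2c1O[C@H](c1ccc(O)c(O)c1)[C@@H](O)C2 | target

## Step count and least certain steps

Total step count: 11. Longest linear sequence: 7 steps (steps 1, 2, 3, 7, 8, 10, 11 from 1; equally steps 4, 5, 6, 7, 8, 10, 11 from 5).

Step 8 (key step, proposed new method). The intramolecular ipso attack may be outrun by intermolecular alkylation of the free C6 of another molecule, or by protodesilylation of the very electron-rich aryl–silicon bond by adventitious acid. If the spiro transition state is too strained, the cation may instead lose the C3 proton. The fallback uses known chemistry, sets out from 6 and 4 and returns at 13. Silylation of the C3 alcohol of 6 (TESCl, imidazole) gives 3-O-triethylsilyl-penta-O-benzyl-dihydromyricetin F1. Aryllithium 9, made from 4 as in step 7, adds to its C4 carbonyl to give the tertiary carbinol F2, whose C4 configuration is irrelevant. Acid (BF3·OEt2, CH2Cl2, −40 °C) ionises the tertiary benzylic alcohol and triggers a pinacol-type rearrangement. The C3 hydrogen, axial and α in the 2,3-trans series, shifts suprafacially to the α face of C4 and the silyl group is lost, giving the 2α,4β-diaryl-chroman-3-one F3. Hydride reduction (NaBH4/CeCl3 or LiAlH(O-t-Bu)3, −78 °C) should occur on the axial α face, because the β face is screened by the axial 4β-aryl group, and gives 13.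

Step 7. Double arylation at silicon, hydrolysis of chlorosilane 10 before it meets the hindered alcohol, or benzylic metalation competing with bromine–lithium exchange may erode the tether formation. The fallback sets out from 4 and 8 and returns at 11. Aryllithium 9 is quenched with chlorodimethylsilane to give the isolable, chromatographable 8-(dimethylsilyl)-penta-O-benzyl-(+)-catechin F4. This is joined to 8 by catalytic dehydrogenative Si–O coupling (Ru(II) or Ir(I) catalyst, neutral conditions) to give 11.

Step 4. Base may open the C ring of the flavanonol to the chalcone, with loss of the C2 configuration on reclosure, and air may dehydrogenate it to the flavonol; the chelated 5-OH may alkylate incompletely. The fallback sets out from 5 and returns at 8. Reduction of 5 with NaBH4 and hydrogenolysis of the benzylic 4-OH (H2, Pd/C, AcOH) gives (+)-gallocatechin F5, which has no carbonyl and cannot ring-open in this way. Benzylation (BnBr, K2CO3, DMF) gives 5,7,3',4',5'-penta-O-benzyl-(+)-gallocatechin F6. DDQ oxidation in the presence of methanol, as in step 9, gives 8.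

Step 10. The cation from 14 may alkylate C8 of a second molecule of 14 (self-condensation), attack may spill over to the C6 positions of 13, and facial selectivity may be incomplete. The acid may also re-ionise the 3,4-cis bond of 13. The fallback sets out from 14 and 13 and returns at 16. Bromination of 14 (NBS, CH2Cl2, −78 °C) gives the 8-bromo electrophile F7, in which the nucleophilic carbon is capped. Its TMSOTf coupling with 13 gives the 8-bromo trimer F8. The hydrogenolysis of step 11, run with Et3N (1 equiv), removes the bromine together with the benzyl groups to give 16.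

## Further compounds

F1 | step 8 | 3-O-triethylsilyl-5,7,3',4',5'-penta-O-benzyl-(+)-dihydromyricetin | O(Cc3ccccc3)c1cc(OCc3ccccc3)c2c(c1)O[C@H](c1cc(OCc3ccccc3)c(OCc3ccccc3)c(OCc3ccccc3)c1)[C@@H](O[Si](CC)(CC)CC)C2=O

F2 | step 8 | tertiary carbinol: 4-hydroxy-4-(penta-O-benzyl-(+)-catechin-8-yl)-3-O-triethylsilyl-penta-O-benzyl-gallocatechin (C4 epimers, configuration irrelevant) | O(Cc3ccccc3)c1cc(OCc3ccccc3)c2c(c1)O[C@H](c1cc(OCc3ccccc3)c(OCc3ccccc3)c(OCc3ccccc3)c1)[C@@H](O[Si](CC)(CC)CC)C2(O)c1c(OCc3ccccc3)cc(OCc3ccccc3)c4c1O[C@H](c1ccc(OCc3ccccc3)c(OCc3ccccc3)c1)[C@@H](OCc3ccccc3)C4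

F3 | step 8 | (2R)-2α,4β-diaryl-chroman-3-one: 3-oxo analogue of 13 (2,4-trans) | O(Cc3ccccc3)c1cc(OCc3ccccc3)c2c(c1)O[C@H](c1cc(OCc3ccccc3)c(OCc3ccccc3)c(OCc3ccccc3)c1)C(=O)[C@H]2c1c(OCc3ccccc3)cc(OCc3ccccc3)c4c1O[C@H](c1ccc(OCc3ccccc3)c(OCc3ccccc3)c1)[C@@H](OCc3ccccc3)C4

F4 | step 7 | 8-(dimethylsilyl)-3,5,7,3',4'-penta-O-benzyl-(+)-catechin | O(Cc3ccccc3)c1cc(OCc3ccccc3)c2c(c1[SiH](C)C)O[C@H](c1ccc(OCc3ccccc3)c(OCc3ccccc3)c1)[C@@H](OCc3ccccc3)C2

F5 | step 4 | (+)-gallocatechin, (2R,3S) | Oc1cc(O)c2c(c1)O[C@H](c1cc(O)c(O)c(O)c1)[C@@H](O)C2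

F6 | step 4 | 5,7,3',4',5'-penta-O-benzyl-(+)-gallocatechin | O(Cc3ccccc3)c1cc(OCc3ccccc3)c2c(c1)O[C@H](c1cc(OCc3ccccc3)c(OCc3ccccc3)c(OCc3ccccc3)c1)[C@@H](O)C2

F7 | step 10 | 8-bromo derivative of 14 | O(Cc3ccccc3)c1cc(OCc3ccccc3)c2c(c1Br)O[C@H](c1ccc(OCc3ccccc3)c(OCc3ccccc3)c1)[C@@H](O)[C@H]2OCCOCC

F8 | step 10 | 8-bromo derivative of 15 (bromine on C8 of the upper unit) | O(Cc3ccccc3)c1cc(OCc3ccccc3)c2c(c1Br)O[C@H](c1ccc(OCc3ccccc3)c(OCc3ccccc3)c1)[C@@H](O)[C@@H]2c1c(OCc3ccccc3)cc(OCc3ccccc3)c2c1O[C@H](c1cc(OCc3ccccc3)c(OCc3ccccc3)c(OCc3ccccc3)c1)[C@@H](O)[C@H]2c1c(OCc3ccccc3)cc(OCc3ccccc3)c2c1O[C@H](c1ccc(OCc3ccccc3)c(OCc3ccccc3)c1)[C@@H](OCc3ccccc3)C2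

A1 | alternative 1 | penta-O-benzyl-(+)-gallocatechin-(4α→8)-penta-O-benzyl-(+)-catechin (3,4-trans epimer of 13) | O(Cc3ccccc3)c1cc(OCc3ccccc3)c2c(c1)O[C@H](c1cc(OCc3ccccc3)c(OCc3ccccc3)c(OCc3ccccc3)c1)[C@@H](O)[C@@H]2c1c(OCc3ccccc3)cc(OCc3ccccc3)c2c1O[C@H](c1ccc(OCc3ccccc3)c(OCc3ccccc3)c1)[C@@H](OCc3ccccc3)C2

A2 | alternative 2 | 3,5-bis(benzyloxy)-2-[hydroxy(penta-O-benzyl-(+)-catechin-8-yl)methyl]phenol (carbinol epimers, lost on quinone methide formation) | Oc1cc(OCc3ccccc3)cc(OCc3ccccc3)c1C(O)c1c(OCc3ccccc3)cc(OCc3ccccc3)c2c1O[C@H](c1ccc(OCc3ccccc3)c(OCc3ccccc3)c1)[C@@H](OCc3ccccc3)C2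

A3 | alternative 2 | (E)-2-[2-(3,4,5-tris(benzyloxy)phenyl)ethenyl]-4,4,5,5-tetramethyl-1,3,2-dioxaborolane | CC1(C)OB(/C=C/c2cc(OCc3ccccc3)c(OCc3ccccc3)c(OCc3ccccc3)c2)OC1(C)C

A4 | alternative 3 | tertiary carbinol: 4-hydroxy-4-(penta-O-benzyl-(+)-catechin-8-yl)-3,5,7,3',4',5'-hexa-O-benzyl-gallocatechin (C4 epimers) | O(Cc3ccccc3)c1cc(OCc3ccccc3)c2c(c1)O[C@H](c1cc(OCc3ccccc3)c(OCc3ccccc3)c(OCc3ccccc3)c1)[C@@H](OCc3ccccc3)C2(O)c1c(OCc3ccccc3)cc(OCc3ccccc3)c4c1O[C@H](c1ccc(OCc3ccccc3)c(OCc3ccccc3)c1)[C@@H](OCc3ccccc3)C4
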